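(The readings come from a simulation for an exercise.)

One Z cannot sit in two products at once. So you keep books on Z, which I treat as the limiting reagent against E.

| flask | E | Z | G | remark | time |
|---|---|---|---|---|---|
| north | 1.5 M | 1.2 M | 0.50 M | run made earlier |  |
| north-west | 1 M | 1.2 M | 1 M | run made earlier |  |
| red | 1.0 M | 1.60 M | 0.500 M |  | 10 min |
| green | 1.0 M | 1.20 M | 0.500 M |  | 10 min |

- north (time / min: E / %, J / %): 0.500: 95.4, 4.4; 1.00: 91.9, 7.6; 2.50: 87.0, 14.1; 6.00: 80.8, 19.6
- north-west (time / min: E / %, J / %): 1.50: 92.8, 7.5; 3.00: 90.7, 9.6; 5.00: 89.4, 10.4; 6.00: 88.5, 12.4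

(scatter of a reading: 0.5 percentage points)

* part of the E that has reacted at the end, red
* part of the E that has reacted at the end, green
* what raising the concentration of Z from its lowest to its highest value here does to the part of the E that has reacted (changes below 5 percentage points count as none) (no change / it rises / it falls)

First entry: the north-west run, with more G but also less E, ends lower in J, so I assume that G takes Z and debit one Z per G. What remains, [Z] − [G], is spendable. Second entry: divide it by the J of the last reading.

north: 0.700 M / 0.294 M = 2.38

north-west: 0.200 M / 0.124 M = 1.61

mean: 2.00

J is still rising at the last reading of both runs, so both values can read high. The mean is the Z price, the spendable Z paid per J made. It is a reading and carries the scatter of the runs.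

Now close the books for E charged at 1.0 M:

green: 0.700 M / (2.00 × 1.0 M) = 35.1%

red: 1.10 M / (2.00 × 1.0 M) = 55.1%

These are my estimates for 10 min. The gap of 20 percentage points exceeds the margin of 5 points, so I expect the part reacted to rise with Z.

The forecast differs. It gives 21.5% for red and 19% for green, with no change, and it warns: “Z was never varied, so its role is unknown”.

The flask gives 43.5% for red and 29.5% for green. With Z raised from its lowest to its highest value, the answer is: it rises, by 14 points.

    E + Z → Q + J (k = 0.00180 M⁻¹ s⁻¹)
    Z + Q ⇌ X, settled at all times (K = 1100 M⁻¹)
    Z + G → L (k = 0.0450 M⁻¹ s⁻¹)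
    Q → D (k = 0.0190 s⁻¹)

In the scheme, Z goes one to L per G, one per J in the first step, and one into each X. In green at 10.0 min, X stands at 0.283 M against 0.00209 M of Q and 0.00987 M of D. The price leaves 0.112 M of Z in green, and the flask holds 0.123 M free. Now take the neighbour, green with 3.0 M of Z. Its budget comes to 125% of the E, more than the E charged. In that flask 78.3% of the E has reacted at 10.0 min. The price leaves 0.937 M of Z there, and that flask holds 0.940 M free.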